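Counted one to one, a stall looks impossible in the gamma run: it has 2.00 equivalents of nucleophile, and yet the electrophile readings stand still near 54.3 %.

| flask | electrophile | nucleophile | buffer base | buffer acid | remark | time |
|---|---|---|---|---|---|---|
| gamma | 0.010 M | 0.020 M | 0.060 M | 6 mM | run made earlier |  |
| zeta | 0.015 M | 0.020 M | 0.060 M | 6 mM | run made earlier |  |
| flask | 0.020 M | 0.0200 M | 0.0600 M | 6.00 mM |  | 5.0 h |

| run | time / h | electrophile / % | target / % |
|---|---|---|---|
| gamma | 0.500 | 69.4 | 30.4 |
| gamma | 1.50 | 60.4 | 37.8 |
| gamma | 3.00 | 54.7 | 44.0 |
| gamma | 4.00 | 55.0 | 44.7 |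
| gamma | 6.00 | 53.6 | 47.4 |
| zeta | 1.33 | 63.5 | 35.3 |
| zeta | 2.50 | 58.4 | 38.5 |
| zeta | 4.00 | 58.2 | 39.7 |
| zeta | 5.00 | 59.6 | 40.6 |
| zeta | 6.00 | 59.8 | 39.8 |

(standard deviation of a reading: 1 percentage point)

- the earlier runs do not show the pH; that part of a forecast is a guess

- part of the electrophile that has reacted at 5.0 h
- pH of the solution at 5.0 h

My reckoning takes the stall for a lack of nucleophile, lost to itself in a second-order side step. So count turnovers. Let s, the waste factor (a selectivity factor), say how many times faster nucleophile is spent on itself than on electrophile at equal concentrations. Then each electrophile consumed costs 1 + s·c(nucleophile)/c(electrophile) nucleophiles. Integrated down to zero nucleophile, with charged concentrations: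

share of electrophile left = [1 + (s − 1)·c(nucleophile)/c(electrophile)]^(−1/(s − 1))

Solved for the plateau read in the gamma run, this gives a value that carries the scatter of those readings:

s = 4.34

For zeta it then gives 60.2 % left, against a read 59.2 %. That is a real test, since zeta played no part in s. For the flask I get 35.6 % reacted; the pH stays a guess.

The forecast gave 37 % (34 % to 40 %) and pH 7.8 (6.5 to 9.5), on “a reversible reaction reaching equilibrium”.

The flask gives 36.1 % reacted, at pH 8.70.

    electrophile + nucleophile → acid + target + leaving group (k = 0.0310 M⁻¹ s⁻¹)
    protonated nucleophile ⇌ nucleophile + acid, settled at all times (K = 1.60 × 10⁻⁸ M)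
    buffer acid ⇌ buffer base + acid, settled at all times (K = 7.90 × 10⁻⁹ M)
    2 nucleophile → self-condensation product (k = 0.0700 M⁻¹ s⁻¹)

In the flask the electrophile's half-life by the target step alone is 0.31 h at the charged concentrations, shorter than the 5.0 h of the run. At the asked time its half-life by that step is 74 d, far longer than the run, with 0.017 % of the nucleophile, the limiting reagent, left against 64 % of the electrophile. For a neighbour flask, charged like the flask but with 0.050 M of nucleophile, s gives 48.8 % reacted; that neighbour gives 49.8 %.

(The readings stem from a simulated flask from invented constants; the scatter is artificial.)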